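## The problem

The target 30 is a stilbenoid trimer built on a pentasubstituted central benzene (ring C; its carbons are lettered a to f here). Carbons a and c carry the oxygens of two trans-2-aryl-2,3-dihydrofurans, furan A closing onto f and furan B onto d; b is the only ring C–H and e carries a methylene group. This methylene, the diarylmethine carbon bearing the 2,4-dihydroxyphenyl group, two neighbouring carbons of the resorcinol-type ring B, C3 of furan B (C3B) and ring C carbons d and e make up a seven-membered carbocycle, so C3B belongs to both furan B and the seven-membered ring. There are five stereocentres, all R: C2A and C3A, C2B and C3B, and the diarylmethine. Within each furan C2 can follow C3, because the benzylic C2–O bond can ionise and reclose to the more stable trans isomer; C3B faces the diarylmethine across the seven-membered ring and can be controlled by it; the furan A pair is insulated from the other three centres by the flat ring C and needs control from outside the molecule. The eight phenols are easily oxidised and must be unmasked last, the benzylic aryl ether bonds and any stilbene intermediate do not tolerate strong acid before that point, and the electron-rich rings invite stray electrophilic substitution. The enabling feature is the shared atom C3B: the bond from ring C carbon d to C3B and the bond from the oxygen on c to C2B close the seven-membered ring and furan B together, and these are the two bonds formed when a phenol adds, carbon then oxygen, across an oxidised aryl alkene; with both ring C oxygens free, d and f are equivalent.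

## Retrosynthesis

**30 to 29.** The last cut is at the eight O–methyl bonds, leading to the octamethyl ether 29. Methyl ethers are the one phenol mask that passes organolithium, fluoride, anodic and basic steps alike; silyl or benzyl groups would fall to one of them. The precursor is no simpler in skeleton but is inert to oxidation. The forward step must remove eight ethers without opening either dihydrofuran for good.

**29 to 22 and 26.** Furan A is cut at C2A–C3A and at O–C2A. This gives the ortho-hydroxybenzyl sulfone 22, a latent ortho-quinone methide (27), and the enantiopure benzylic sulfonium salt 26, the source of ylide 28. The neighbouring cut, at C(f)–C3A and O–C2A (oxidative union of phenol 18 with a stilbene), would be shorter, but it leaves the site (b or f) and the configuration of the remote furan A pair to chance. The chosen cut fixes the site by where the carbon already sits and the configuration by the reagent. 22 lacks one ring and two stereocentres. The forward reaction must be trans-selective and ylide-controlled.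

**22 to 19 and 20, then 19 to 18.** The sulfone carbon is cut from the 3,5-dimethoxyphenyl ring (Grignard reagent 20) and from sulfur, back to salicylaldehyde 19; the formyl C–C bond at f is then cut to reach phenol 18. Bringing the carbon in through a phenoxide-templated formylation confines the chemistry to ring C, the only ring with a free hydroxyl; an acid-mediated hydroxyalkylation would also engage the dimethoxyarenes. The forward formylation must choose f over b.

**18 to 17 (key cut).** The C(d)–C3B and O–C2B bonds are cut together, opening the seven-membered ring and furan B and erasing two stereocentres. The precursor is the acyclic stilbene bis-phenol 17 with a single stereocentre. Cutting the methine–ring B bond or the CH2–ring C bond instead would form the medium ring and the furan in separate operations and would run a cationic closure next to a finished dihydrofuran. The forward reaction must join carbon d to the alkene carbon remote from the anisyl group and the oxygen to the other alkene carbon, and must translate the methine configuration into that of C3B.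

**17 to 15, then 15 to 7 and 12.** 17 is traced through its bis-silyl ether 16 to the tertiary boronic ester 15 (C–H back to C–B). The methine–ring B bond is then cut to the secondary benzylic carbamate 7 and the arylboronic ester 12. A Friedel–Crafts union of the same two carbons would be racemic and would expose the stilbene to acid, and a benzylic electrophile this electron-rich would not hold its configuration in a metal-catalysed coupling; the boron route is stereospecific at both stages. 7 and 12 are of similar size and each needs few steps. The forward reaction must move a doubly ortho-substituted aryl group from boron to carbon.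

**7 to 6, 5, then 3 and 4; 3 to 2 and 1.** Carbamate 7 comes from alcohol 6, whose carbinol C–H is cut back to ketone 5. 5 is cut at the carbonyl–aryl bond into Weinreb amide 3 and Grignard reagent 4; 3 derives from the bis-silyl ester 2 and the dihydroxy ester 1. The alternative CH2–CO cut would need a benzylic nucleophile from the silyloxy ring, whereas this cut uses a bought aryl nucleophile. The forward sequence needs one enantioselective reduction of an aryl benzyl ketone.

**12 to 10, then 8 and 9.** The C–B bond is traced to the C–Br bond of 10, and the alkene is cut into aldehyde 8 and phosphonate 9. Placing the finished stilbene in the boron partner, instead of carrying a masked aldehyde through the coupling, saves protection and deprotection steps. The forward steps need E-selectivity and a halogen–metal exchange that leaves the alkene alone.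

**26 to 24 and 25; 24 to 23.** The S–benzyl bond is cut to thiolane 24 and alcohol 25, and the two C–S bonds of 24 to the cyclic sulfate 23. A sulfide with a twofold axis has equivalent lone pairs, so the salt has no sulfur stereocentre and forms as one compound.

## Roads not taken

**Alternative 1:** The cut is at the two C3–aryl bonds, C3A–aryl and C3B–ring B, on a symmetric ring C bis-coumarin A1 whose lactone β-carbons become C3A and C3B. In the forward sense A1 takes up two aryl groups from boronic acid A2 under Rh(acac)(C2H4)2 (monovalent rhodium) and a chiral biaryl bisphosphine to give the bis(4-aryl-dihydrocoumarin) A3; no ring closes.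
- Merits: this conjugate arylation is a proven, catalyst-controlled way to such benzylic centres; the double reaction on a symmetric substrate raises the enantiopurity of the major isomer; and since the two new aryl rings are identical, either can later serve as ring B.
- Weak points: each lactone of A3 holds one carbon too many, so the carbonyl/methylene pair must be cut down to the single carbon that carries the 4-oxyphenyl group, twice over. The pivaloyloxymethyl group flanks both β-carbons and should slow the arylation. The seven-membered ring and the diarylmethine would be left to a late cationic closure with substrate control only.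
- Comparison: for the absolute configuration of C3A and C3B this road is better founded than the chosen plan, which relies on substrate control in an untested step and on a chiral ylide. The chosen plan sets against it a key step that makes two rings and two stereocentres with no atoms to remove, and a diarylmethine set early by a stereospecific method.

**Alternative 2:** The cut is at both C2–C3 bonds. The bis(aryldiazoacetate) A4, on treatment with dirhodium tetrakis[N-phthaloyl-tert-leucinate], Rh2(PTTL)4 (divalent rhodium), as whichever antipode gives 2R,3S in each furan, should insert each carbene into the adjacent 4-methoxybenzylic ether C–H bond and close both dihydrofurans, giving the bis(cis-2-aryl-3-methoxycarbonyl-dihydrofuran) A5.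
- Merits: two rings and four stereocentres arise in one catalytic, precedented step under catalyst control; in ring-forming power it equals the chosen key step and in precedent it is ahead.
- Weak points: A5 is cis and carries an ester at each C3 where the target carries an aryl ring. Each ester must be epimerised and then exchanged for an aryl group at a hindered benzylic carbon, which re-forms C3 under substrate control. The two diazo groups flank the pivaloyloxymethyl group, where ylide formation with the ester carbonyl can compete. The seven-membered ring and the diarylmethine remain unsolved.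
- Comparison: the chosen plan has to answer for its lack of precedent; in return its key step delivers the final substitution at C3B and the carbocycle directly.

**Alternative 3:** The cut is at both C2–aryl bonds. The diacid A6 is converted in the flask into its bis(N-acyloxyphthalimide) A7, which is reduced at the cathode with NiCl2(dme) (divalent nickel precatalyst) and a bipyridine ligand in the presence of 4-iodoanisole A8 to give the bis(trans-2,3-diaryl-dihydrofuran) A9; no ring closes.
- Merits: the conditions are mild, the 4-oxyphenyl groups come in late (useful for analogues), the trans outcome follows from capture of the α-oxy radical anti to the C3 aryl group, and the reaction type is closer to precedent than step 10.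
- Weak points: the step creates no ring and no skeletal stereocentre; both dihydrofurans and both C3 centres must already be present in A6, which needs its own enantioselective synthesis. Two hindered secondary radicals must couple in one molecule, with reduction to the C–H compound as the likely leak. The carbocycle is again left for later.
- Comparison: this key step is safer than the chosen one but contributes least to the architecture; the chosen plan spends its risk where the two rings and C3B are formed.

Key step: step 10

Assumptions:
- The Grignard solutions 4 and 20 and the cyclic sulfate 23 are taken as purchasable.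
- The (2R,5R)-ylide 28 is taken to add through the same face as in its benzylidene transfers to aldehydes, which corresponds to 2R,3R in furan A. If the sense is opposite, the enantiomeric salt is made in the same way from the enantiomeric sulfate.

## Route

Step 1
Reactants: 1 methyl 2-(3,5-dihydroxyphenyl)acetate
Product: 2 methyl 2-[3,5-bis(triisopropylsilyloxy)phenyl]acetate
Conditions: TIPSCl, imidazole, DMF, rt
Reagents that add atoms: triisopropylsilyl chloride, CC(C)[Si](Cl)(C(C)C)C(C)C
Why: Standard silylation of phenols; the bulky silyl ethers withstand Grignard and alkyllithium reagents, direct ortho-lithiation poorly, and are later removed by fluoride without acid.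

Step 2
Reactants: 2 methyl 2-[3,5-bis(triisopropylsilyloxy)phenyl]acetate
Product: 3 N-methoxy-N-methyl-2-[3,5-bis(triisopropylsilyloxy)phenyl]acetamide
Conditions: MeNH(OMe)·HCl, iPrMgCl, THF, −20 to 0 °C
Reagents that add atoms: N,O-dimethylhydroxylamine hydrochloride, CNOC.Cl
Why: Aminolysis of the ester by the magnesium amide of N,O-dimethylhydroxylamine; the Weinreb amide stops the next addition at the ketone.

Step 3
Reactants: 3 N-methoxy-N-methyl-2-[3,5-bis(triisopropylsilyloxy)phenyl]acetamide; 4 (2,4-dimethoxyphenyl)magnesium bromide
Product: 5 1-(2,4-dimethoxyphenyl)-2-[3,5-bis(triisopropylsilyloxy)phenyl]ethan-1-one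
Conditions: THF, 0 °C to rt; aq. NH4Cl
Reagents that add atoms: none
Why: Weinreb ketone synthesis; the chelated tetrahedral adduct prevents over-addition, and an excess of 4 makes up for partial enolisation of the arylacetamide.

Step 4
Reactants: 5 1-(2,4-dimethoxyphenyl)-2-[3,5-bis(triisopropylsilyloxy)phenyl]ethan-1-one
Product: 6 (1S)-1-(2,4-dimethoxyphenyl)-2-[3,5-bis(triisopropylsilyloxy)phenyl]ethan-1-ol
Conditions: (R)-1-methyl-3,3-diphenyl-tetrahydro-1H,3H-pyrrolo[1,2-c][1,3,2]oxazaborole ((R)-Me-CBS, 10 mol%), BH3·SMe2, THF, −20 °C; MeOH
Reagents that add atoms: none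
Why: Corey–Bakshi–Shibata reduction; the aryl group acts as the large and the benzylic methylene as the small substituent, so the (R)-catalyst should deliver hydride to give the S carbinol, as with acetophenone-type ketones.

Step 5
Reactants: 6 (1S)-1-(2,4-dimethoxyphenyl)-2-[3,5-bis(triisopropylsilyloxy)phenyl]ethan-1-ol
Product: 7 (1S)-1-(2,4-dimethoxyphenyl)-2-[3,5-bis(triisopropylsilyloxy)phenyl]ethyl N,N-diisopropylcarbamate
Conditions: iPr2NCOCl, Et3N, CH2Cl2, reflux
Reagents that add atoms: N,N-diisopropylcarbamoyl chloride, CC(C)N(C(C)C)C(Cl)=O
Why: O-Carbamoylation leaves the stereocentre untouched; the hindered carbamate is the directing group and later the leaving group of the lithiation–borylation.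

Step 6
Reactants: 8 2-bromo-3,5-dimethoxybenzaldehyde; 9 diethyl (4-methoxybenzyl)phosphonate
Product: 10 (E)-2-bromo-1,5-dimethoxy-3-[2-(4-methoxyphenyl)ethenyl]benzene
Conditions: KOtBu, THF, 0 °C to rt
Reagents that add atoms: none
Why: Horner–Wadsworth–Emmons olefination with a benzylic phosphonate, which gives the E-stilbene.

Step 7
Reactants: 10 (E)-2-bromo-1,5-dimethoxy-3-[2-(4-methoxyphenyl)ethenyl]benzene
Product: 12 2-{2,4-dimethoxy-6-[(E)-2-(4-methoxyphenyl)ethenyl]phenyl}-4,4,5,5-tetramethyl-1,3,2-dioxaborolane, via aryllithium 11 (not isolated)
Conditions: nBuLi, THF, −78 °C; iPrOBpin, −78 °C to rt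
Reagents that add atoms: 2-isopropoxy-4,4,5,5-tetramethyl-1,3,2-dioxaborolane, CC(C)OB1OC(C)(C)C(C)(C)O1
Why: Bromine–lithium exchange at −78 °C is faster than any addition to the stilbene, and the aryllithium is trapped by the borate to give the pinacol boronic ester; this avoids a sluggish catalytic borylation of a doubly ortho-substituted, electron-rich bromide.

Step 8
Reactants: 7 (1S)-1-(2,4-dimethoxyphenyl)-2-[3,5-bis(triisopropylsilyloxy)phenyl]ethyl N,N-diisopropylcarbamate; 12 2-{2,4-dimethoxy-6-[(E)-2-(4-methoxyphenyl)ethenyl]phenyl}-4,4,5,5-tetramethyl-1,3,2-dioxaborolane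
Product: 15 (R)-tertiary pinacol boronic ester carrying the 2,4-dimethoxyphenyl group, ring B with its E-4-methoxystyryl group and the 3,5-bis(triisopropylsilyloxy)benzyl group on the boron-bearing carbon, via lithiated carbamate 13 (not isolated), via lithium boronate complex 14 (not isolated)
Conditions: sBuLi, Et2O, −78 °C; 12, −78 °C; MgBr2·OEt2/MeOH, −78 °C to rt
Reagents that add atoms: none
Why: Lithiation–borylation of a secondary benzylic carbamate: carbamate-directed deprotonation and borylation both occur with retention, and the aryl group then shifts from boron to carbon anti to the departing carbamate, so C–O is replaced by C–ring B with inversion and the S carbamate gives the R boronic ester. The magnesium salt speeds the 1,2-shift of the hindered complex and suppresses its dissociation.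

Step 9
Reactants: 15 (R)-tertiary pinacol boronic ester
Product: 17 5-[(2R)-2-(2,4-dimethoxyphenyl)-2-{2,4-dimethoxy-6-[(E)-2-(4-methoxyphenyl)ethenyl]phenyl}ethyl]benzene-1,3-diol, via bis-silyl triarylethane 16 (not isolated)
Conditions: CsF, H2O, 1,4-dioxane, 45 °C; then TBAF, THF, 0 °C to rt; aq. NH4Cl
Reagents that add atoms: none
Why: Fluoride-promoted protodeboronation of tertiary diarylalkyl boronic esters is stereoretentive, so hydrogen takes the place of boron and the methine is R; fluoride then removes both silyl groups under non-acidic conditions that spare the acid-sensitive stilbene.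

Step 10
Reactants: 17 5-[(2R)-2-(2,4-dimethoxyphenyl)-2-{2,4-dimethoxy-6-[(E)-2-(4-methoxyphenyl)ethenyl]phenyl}ethyl]benzene-1,3-diol
Product: 18 core phenol: ring C (free hydroxyl on a) fused at c/d to trans furan B (2R-(4-methoxyphenyl), 3R), with C3B bonded to the 3,5-dimethoxy ring B, which is bonded to the (R)-CH(2,4-dimethoxyphenyl) methine, whose CH2 is attached to e
Conditions: undivided cell, carbon (RVC) anode, Pt cathode, constant current, LiClO4 (0.1 M), (CF3)2CHOH/CH2Cl2 1:1, 2,6-lutidine, 0 °C, 2 mM, about 2.1 F/mol
Reagents that add atoms: none
Why: Proposed new method: one-electron oxidation at the anode gives the 4-methoxystilbene radical cation (oxidation of the resorcinol instead leads to the same bond), and ring C carbon d, ortho to one hydroxyl and para to the other, attacks the alkene carbon remote from the anisyl group in a 7-exo-trig closure that leaves an anisyl-stabilised benzylic radical. A second electron transfer and loss of a proton give the benzylic cation, which the neighbouring phenol oxygen captures in a 5-exo closure (onto the quinone-methide-like form of the cation) to complete furan B. The closest known reaction type is the anodic or photoredox oxidative [3+2] cycloaddition of phenols with electron-rich styrenes to trans-2-aryl-2,3-dihydrobenzofurans, which has not been run intramolecularly through a medium ring or with a resorcinol as the phenol. Regioselectivity rests on ring size (seven against eight) and on the better stabilisation of spin and charge beside the anisyl ring; d and f are equivalent in the symmetric resorcinol and carbon b cannot reach the alkene. C3B is controlled by the preset methine: allylic strain against the ring B methoxy group keeps the methine hydrogen in the plane of ring B, the 2,4-dimethoxyphenyl group pseudo-axial on one face and the CH2–ring C arm on the other, while the styryl group turns its anisyl-bearing carbon away from the methine, so ring C should add to the alkene face that gives 3R. C2B is controlled by C3B: the cation closes with the anisyl group anti to ring B, and since this C–O bond can ionise again in hexafluoroisopropanol, trans is also the thermodynamic result. The step needs oxidation of the stilbene–resorcinol pair in preference to the three dimethoxyarenes and to the product phenol; the lower potential of the 4-methoxystilbene, the radical-cation-stabilising solvent, high dilution and a charge limit near two faraday per mole are expected to secure this.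

Step 11
Reactants: 18 core phenol
Product: 19 core salicylaldehyde (18 with a formyl group on carbon f, ortho to the hydroxyl on a)
Conditions: MgCl2, Et3N, (CH2O)n, MeCN, reflux
Reagents that add atoms: paraformaldehyde (formaldehyde), C=O
Why: Magnesium-phenoxide-templated ortho-formylation (Casnati–Skattebøl type) touches only the ring with the free phenol; of its two ortho carbons, f is para to the furan B oxygen and should react in preference to b, which lies between two oxygens, as in formylations of 5-alkylresorcinol ethers.

Step 12
Reactants: 19 core salicylaldehyde; 20 (3,5-dimethoxyphenyl)magnesium chloride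
Product: 22 core sulfone (carbon f carries CH(3,5-dimethoxyphenyl)(p-tolylsulfonyl); both epimers at this carbon), via benzhydrol 21 (not isolated)
Conditions: 20 (3 equiv), THF, 0 °C to rt; aq. NH4Cl; crude 21, p-TolSO2Na, HCO2H/H2O/THF, rt
Reagents that add atoms: sodium p-toluenesulfinate, Cc1ccc(S(=O)[O-])cc1.[Na+]
Why: Grignard addition to the salicylaldehyde (one equivalent is consumed by the phenol) gives the ortho-hydroxybenzhydrol, which ionises readily in formic acid and is captured by sulfinate to give a bench-stable, base-triggered precursor of the ortho-quinone methide. The configuration of the new carbon is of no consequence.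

Step 13
Reactants: 23 (4S,7S)-4,7-dimethyl-1,3,2-dioxathiepane 2,2-dioxide
Product: 24 (2R,5R)-2,5-dimethylthiolane
Conditions: Na2S·9H2O, DMSO, 60 °C
Reagents that add atoms: sodium sulfide, [Na+].[Na+].[S-2]
Why: Double SN2 displacement (opening of the cyclic sulfate, then 5-exo-tet closure of the thiolate onto the sulfate monoester) inverts both carbons, so the S,S sulfate gives the R,R thiolane.

Step 14
Reactants: 24 (2R,5R)-2,5-dimethylthiolane; 25 4-methoxybenzyl alcohol
Product: 26 (2R,5R)-1-(4-methoxybenzyl)-2,5-dimethylthiolan-1-ium tetrafluoroborate
Conditions: HBF4·OEt2, CH2Cl2, 0 °C to rt; Et2O (precipitation)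
Reagents that add atoms: tetrafluoroboric acid diethyl etherate, [H+].F[B-](F)(F)F
Why: Acid ionises the 4-methoxybenzyl alcohol and the sulfide captures the cation (SN1 S-alkylation); the two lone pairs of the C2-symmetric sulfide are equivalent, so one sulfonium salt forms, with a non-nucleophilic counter-ion.

Step 15
Reactants: 22 core sulfone; 26 (2R,5R)-1-(4-methoxybenzyl)-2,5-dimethylthiolan-1-ium tetrafluoroborate
Product: 29 octamethyl ether of the target (furan A 2R,3R trans, furan B 2R,3R trans, methine R), via ortho-quinone methide 27 (not isolated), via sulfonium ylide 28 (not isolated)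
Conditions: Cs2CO3, CH2Cl2, 0 °C to rt
Reagents that add atoms: none
Why: Formal [4+1] annulation of an ortho-quinone methide with a sulfur ylide: base expels sulfinate from the phenoxide of 22, the benzylic ylide adds to the exocyclic carbon (C2A–C3A bond), and the phenoxide displaces the sulfide with inversion (O–C2A bond). The anti betaine leads to the trans dihydrofuran, and the accessible face of the C2-symmetric ylide should fix C2A, and with it C3A, as R,R by reagent control, independently of the distant stereocentres of the core.

Step 16
Reactants: 29 octamethyl ether of the target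
Product: 30 target octaphenol CNP0154047.1
Conditions: BBr3, CH2Cl2, −78 to 0 °C; MeOH, then H2O
Reagents that add atoms: none
Why: Lewis-acid cleavage of the eight aryl methyl ethers through aryloxyboranes with loss of methyl bromide; no stilbene remains that could cyclise, and any reversible ionisation of a benzylic C2–O bond should return the favoured trans dihydrofuran, so no stereocentre should be lost.

## Compound list

1 | methyl 2-(3,5-dihydroxyphenyl)acetate | COC(=O)Cc1cc(O)cc(O)c1 | starting material
2 | methyl 2-[3,5-bis(triisopropylsilyloxy)phenyl]acetate | COC(=O)Cc1cc(O[Si](C(C)C)(C(C)C)C(C)C)cc(O[Si](C(C)C)(C(C)C)C(C)C)c1 | intermediate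
3 | N-methoxy-N-methyl-2-[3,5-bis(triisopropylsilyloxy)phenyl]acetamide | CON(C)C(=O)Cc1cc(O[Si](C(C)C)(C(C)C)C(C)C)cc(O[Si](C(C)C)(C(C)C)C(C)C)c1 | intermediate
4 | (2,4-dimethoxyphenyl)magnesium bromide (THF solution) | COc1ccc([Mg]Br)c(OC)c1 | starting material
5 | 1-(2,4-dimethoxyphenyl)-2-[3,5-bis(triisopropylsilyloxy)phenyl]ethan-1-one | COc1ccc(C(=O)Cc2cc(O[Si](C(C)C)(C(C)C)C(C)C)cc(O[Si](C(C)C)(C(C)C)C(C)C)c2)c(OC)c1 | intermediate
6 | (1S)-1-(2,4-dimethoxyphenyl)-2-[3,5-bis(triisopropylsilyloxy)phenyl]ethan-1-ol | COc1ccc([C@@H](O)Cc2cc(O[Si](C(C)C)(C(C)C)C(C)C)cc(O[Si](C(C)C)(C(C)C)C(C)C)c2)c(OC)c1 | intermediate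
7 | (1S)-1-(2,4-dimethoxyphenyl)-2-[3,5-bis(triisopropylsilyloxy)phenyl]ethyl N,N-diisopropylcarbamate | COc1ccc([C@@H](OC(=O)N(C(C)C)C(C)C)Cc2cc(O[Si](C(C)C)(C(C)C)C(C)C)cc(O[Si](C(C)C)(C(C)C)C(C)C)c2)c(OC)c1 | intermediate
8 | 2-bromo-3,5-dimethoxybenzaldehyde | O=Cc1cc(OC)cc(OC)c1Br | starting material
9 | diethyl (4-methoxybenzyl)phosphonate | CCOP(=O)(Cc1ccc(OC)cc1)OCC | starting material
10 | (E)-2-bromo-1,5-dimethoxy-3-[2-(4-methoxyphenyl)ethenyl]benzene | COc1ccc(/C=C/c2cc(OC)cc(OC)c2Br)cc1 | intermediate
11 | {2,4-dimethoxy-6-[(E)-2-(4-methoxyphenyl)ethenyl]phenyl}lithium (not isolated) | COc1ccc(/C=C/c2cc(OC)cc(OC)c2[Li])cc1 | intermediate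
12 | 2-{2,4-dimethoxy-6-[(E)-2-(4-methoxyphenyl)ethenyl]phenyl}-4,4,5,5-tetramethyl-1,3,2-dioxaborolane | COc1ccc(/C=C/c2cc(OC)cc(OC)c2B2OC(C)(C)C(C)(C)O2)cc1 | intermediate
13 | (S)-α-lithiated carbamate from 7 (lithium in place of the carbinol hydrogen; not isolated) | COc1ccc([C@@]([Li])(OC(=O)N(C(C)C)C(C)C)Cc2cc(O[Si](C(C)C)(C(C)C)C(C)C)cc(O[Si](C(C)C)(C(C)C)C(C)C)c2)c(OC)c1 | intermediate
14 | lithium boronate complex of 13 and 12 (S at carbon; not isolated) | COc1ccc([C@@]([B-]2(OC(C)(C)C(C)(C)O2)c2c(OC)cc(OC)cc2/C=C/c2ccc(OC)cc2)(OC(=O)N(C(C)C)C(C)C)Cc2cc(O[Si](C(C)C)(C(C)C)C(C)C)cc(O[Si](C(C)C)(C(C)C)C(C)C)c2)c(OC)c1.[Li+] | intermediate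
15 | 2-[(1R)-1-(2,4-dimethoxyphenyl)-1-{2,4-dimethoxy-6-[(E)-2-(4-methoxyphenyl)ethenyl]phenyl}-2-[3,5-bis(triisopropylsilyloxy)phenyl]ethyl]-4,4,5,5-tetramethyl-1,3,2-dioxaborolane | COc1ccc([C@](B2OC(C)(C)C(C)(C)O2)(c2c(OC)cc(OC)cc2/C=C/c2ccc(OC)cc2)Cc2cc(O[Si](C(C)C)(C(C)C)C(C)C)cc(O[Si](C(C)C)(C(C)C)C(C)C)c2)c(OC)c1 | intermediate
16 | (R)-bis-silyl triarylethane: 17 with both phenols as triisopropylsilyl ethers (not isolated) | COc1ccc([C@H](c2c(OC)cc(OC)cc2/C=C/c2ccc(OC)cc2)Cc2cc(O[Si](C(C)C)(C(C)C)C(C)C)cc(O[Si](C(C)C)(C(C)C)C(C)C)c2)c(OC)c1 | intermediate
17 | 5-[(2R)-2-(2,4-dimethoxyphenyl)-2-{2,4-dimethoxy-6-[(E)-2-(4-methoxyphenyl)ethenyl]phenyl}ethyl]benzene-1,3-diol | COc1ccc([C@H](c2c(OC)cc(OC)cc2/C=C/c2ccc(OC)cc2)Cc2cc(O)cc(O)c2)c(OC)c1 | intermediate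
18 | core phenol: seven-membered ring and trans furan B closed (furan B 2R,3R; methine R; free hydroxyl on a) | Oc1cc2c3c(c1)C[C@H](c1ccc(OC)cc1OC)c1c(OC)cc(OC)cc1[C@H]3[C@H](c1ccc(OC)cc1)O2 | intermediate
19 | core salicylaldehyde: 18 with CHO on f | O=Cc1c(O)cc2c3c1C[C@H](c1ccc(OC)cc1OC)c1c(OC)cc(OC)cc1[C@H]3[C@H](c1ccc(OC)cc1)O2 | intermediate
20 | (3,5-dimethoxyphenyl)magnesium chloride (THF solution) | COc1cc(OC)cc([Mg]Cl)c1 | starting material
21 | core benzhydrol: 18 with CH(OH)(3,5-dimethoxyphenyl) on f, both carbinol epimers (not isolated) | COc1cc(OC)cc(C(O)c2c(O)cc3c4c2C[C@H](c2ccc(OC)cc2OC)c2c(OC)cc(OC)cc2[C@H]4[C@H](c2ccc(OC)cc2)O3)c1 | intermediate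
22 | core sulfone: 18 with CH(3,5-dimethoxyphenyl)(p-tolylsulfonyl) on f, both epimers | COc1cc(OC)cc(C(c2c(O)cc3c4c2C[C@H](c2ccc(OC)cc2OC)c2c(OC)cc(OC)cc2[C@H]4[C@H](c2ccc(OC)cc2)O3)S(=O)(=O)c2ccc(C)cc2)c1 | intermediate
23 | (4S,7S)-4,7-dimethyl-1,3,2-dioxathiepane 2,2-dioxide | C[C@H]1CC[C@H](C)OS(=O)(=O)O1 | starting material
24 | (2R,5R)-2,5-dimethylthiolane | C[C@@H]1CC[C@@H](C)S1 | intermediate
25 | 4-methoxybenzyl alcohol | COc1ccc(CO)cc1 | starting material
26 | (2R,5R)-1-(4-methoxybenzyl)-2,5-dimethylthiolan-1-ium tetrafluoroborate | C[C@@H]1CC[C@@H](C)[S+]1Cc1ccc(OC)cc1.F[B-](F)(F)F | intermediate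
27 | ortho-quinone methide from 22 (carbonyl at a, exocyclic C=CH(3,5-dimethoxyphenyl) at f, alkene geometry open; not isolated) | COc1cc(OC)cc(C=C2C(=O)C=C3O[C@@H](c4ccc(OC)cc4)[C@H]4C3=C2C[C@H](c2ccc(OC)cc2OC)c2c(OC)cc(OC)cc24)c1 | intermediate
28 | (2R,5R)-2,5-dimethylthiolanium (4-methoxyphenyl)methylide (not isolated) | C[C@@H]1CC[C@@H](C)[S+]1[CH-]c1ccc(OC)cc1 | intermediate
29 | octamethyl ether of the target (all five stereocentres R) | COc1ccc([C@@H]2Oc3cc4c5c(c3[C@H]2c2cc(OC)cc(OC)c2)C[C@H](c2ccc(OC)cc2OC)c2c(OC)cc(OC)cc2[C@H]5[C@H](c2ccc(OC)cc2)O4)cc1 | intermediate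
30 | CNP0154047.1 (furan A 2R,3R; furan B 2R,3R; diarylmethine R) | Oc1ccc([C@@H]2Oc3cc4c5c(c3[C@H]2c2cc(O)cc(O)c2)C[C@H](c2ccc(O)cc2O)c2c(O)cc(O)cc2[C@H]5[C@H](c2ccc(O)cc2)O4)cc1 | target

## Step count and least certain steps

Total: 16 steps. Longest linear sequence: 12 steps (1–5, 8–12, 15, 16); the ring B branch (6, 7) and the sulfonium branch (13, 14) have two steps each.

**Step 10 (key step, the one labelled as a new method).**
- Most likely failure: further oxidation of the product phenol or intermolecular coupling of the radical cation, because the product is about as electron-rich as the substrate; next, incomplete face selection at C3B if the styryl rotamer preference is weaker than assumed.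
- Fallback by known reactions, from 16 (isolated by leaving out the fluoride treatment of step 9) back to 18:
  - Lemieux–Johnson cleavage of the stilbene (OsO4 cat., NaIO4, 2,6-lutidine, dioxane/H2O) should give the bis-silyl aldehyde F1.
  - TBAF should give the bis-phenol aldehyde F2.
  - In formic acid with sodium p-toluenesulfinate, carbon d should close the seven-membered ring by intramolecular Friedel–Crafts hydroxyalkylation, and sulfinate should capture the doubly activated benzhydryl position to give the cyclic sulfone F3.
  - Treatment of F3 with salt 26 and Cs2CO3 should generate the ring C quinone methide, which accepts the ylide at the future C3B; the phenoxide on c then closes furan B to give 18. Ylide control and approach anti to the pseudo-axial 2,4-dimethoxyphenyl group act in this step.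

**Step 8.**
- Most likely failure: slow or reversible formation of the boronate complex from the doubly ortho-substituted boronic ester, so that carbamate is recovered or its configuration erodes before the 1,2-shift.
- Fallback, from 6 (the racemate from NaBH4 reduction of 5 serves as well) back to 16:
  - Friedel–Crafts benzylation of 1-bromo-3,5-dimethoxybenzene by 6 in (CF3)2CHOH (Bi(OTf)3 cat. if needed) should bond the benzylic carbon to the ring carbon between bromine and methoxy and give the racemic aryl bromide F4.
  - Heck coupling with 4-methoxystyrene (Pd(OAc)2, P(o-tol)3, Et3N, DMF, 100 °C) should give the racemic bis-silyl triarylethane F5.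
  - Preparative chromatography on a chiral stationary phase would then supply 16. This costs half the material but does not depend on transferring a hindered aryl group from boron.

**Step 11.**
- Most likely failure: formylation at b instead of f, since both carbons are ortho to the magnesium phenoxide.
- Fallback, from 18 directly to 22: acid-mediated three-component condensation of 18 with 3,5-dimethoxybenzaldehyde and sodium p-toluenesulfinate in formic acid. This is an untemplated electrophilic substitution in which the carbon para to the furan B oxygen is the electronically preferred site; it bypasses 19 and 21 and makes no new compound.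

**Step 15.**
- Most likely failure: poor facial selectivity at the quinone methide when the preference of the chiral core opposes that of the ylide; formation of the syn betaine and hence some cis dihydrofuran; benzyl transfer from the sulfonium salt to the phenoxide.
- Fallback under catalyst control, from 21 (isolated before the sulfinate treatment) back to 29:
  - MnO2 should oxidise 21 to the ortho-hydroxybenzophenone F6.
  - 4-Methoxybenzyl chloride and K2CO3 should give the 4-methoxybenzyl ether F7.
  - Hydrazine hydrate with acetic acid should give the hydrazone F8.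
  - MnO2 should give the diaryldiazomethane F9.
  - Dirhodium tetrakis[N-phthaloyl-(S)-adamantylglycinate], Rh2(S-PTAD)4, or its antipode, chosen to give 3R, should insert the donor/donor carbene into the benzylic ether C–H bond to give the cis dihydrofuran F10 (2S,3R in furan A).
  - Brief trifluoroacetic acid treatment should epimerise C2A through the benzylic cation to the trans isomer 29.

**Step 16.**
- Most likely failure: incomplete cleavage of eight ethers, opening of a dihydrofuran by bromide at C2 that does not reclose, and air oxidation of the octaphenol during purification.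
- Fallback, from 29 to 30: nucleophilic demethylation with NaSEt in DMF at 130 °C (SN2 at methyl under basic conditions), acetylation of the crude product with Ac2O/pyridine to the octaacetate F11, purification at that stage, and methanolysis with K2CO3 in MeOH under argon.

## Further compounds

F1 | step 10 | 2-[(1R)-1-(2,4-dimethoxyphenyl)-2-[3,5-bis(triisopropylsilyloxy)phenyl]ethyl]-3,5-dimethoxybenzaldehyde | COc1ccc([C@H](c2c(OC)cc(OC)cc2C=O)Cc2cc(O[Si](C(C)C)(C(C)C)C(C)C)cc(O[Si](C(C)C)(C(C)C)C(C)C)c2)c(OC)c1
F2 | step 10 | 2-[(1R)-1-(2,4-dimethoxyphenyl)-2-(3,5-dihydroxyphenyl)ethyl]-3,5-dimethoxybenzaldehyde | COc1ccc([C@H](c2c(OC)cc(OC)cc2C=O)Cc2cc(O)cc(O)c2)c(OC)c1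
F3 | step 10 | cyclic sulfone: dibenzo-fused seven-membered ring from F2 with p-tolylsulfonyl on the carbon between ring B and ring C carbon d (methine R, sulfonyl carbon as both epimers) | Cc1ccc(S(=O)(=O)C2c3cc(OC)cc(OC)c3[C@@H](c3ccc(OC)cc3OC)Cc3cc(O)cc(O)c32)cc1
F4 | step 8 | racemic 2-bromo-1-[1-(2,4-dimethoxyphenyl)-2-[3,5-bis(triisopropylsilyloxy)phenyl]ethyl]-4,6-dimethoxybenzene (bromine ortho to the new bond) | COc1ccc(C(c2c(OC)cc(OC)cc2Br)Cc2cc(O[Si](C(C)C)(C(C)C)C(C)C)cc(O[Si](C(C)C)(C(C)C)C(C)C)c2)c(OC)c1
F5 | step 8 | racemic bis-silyl triarylethane (racemate of 16) | COc1ccc(C(c2c(OC)cc(OC)cc2/C=C/c2ccc(OC)cc2)Cc2cc(O[Si](C(C)C)(C(C)C)C(C)C)cc(O[Si](C(C)C)(C(C)C)C(C)C)c2)c(OC)c1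
F0 | step 11 | none | none
F6 | step 15 | core ortho-hydroxybenzophenone: 18 with a 3,5-dimethoxybenzoyl group on f | COc1cc(OC)cc(C(=O)c2c(O)cc3c4c2C[C@H](c2ccc(OC)cc2OC)c2c(OC)cc(OC)cc2[C@H]4[C@H](c2ccc(OC)cc2)O3)c1
F7 | step 15 | 4-methoxybenzyl ether of F6 | COc1cc(OC)cc(C(=O)c2c(OCc5ccc(OC)cc5)cc3c4c2C[C@H](c2ccc(OC)cc2OC)c2c(OC)cc(OC)cc2[C@H]4[C@H](c2ccc(OC)cc2)O3)c1
F8 | step 15 | hydrazone of F7 | COc1cc(OC)cc(C(=NN)c2c(OCc5ccc(OC)cc5)cc3c4c2C[C@H](c2ccc(OC)cc2OC)c2c(OC)cc(OC)cc2[C@H]4[C@H](c2ccc(OC)cc2)O3)c1
F9 | step 15 | diaryldiazomethane from F8 | COc1cc(OC)cc(C(=[N+]=[N-])c2c(OCc5ccc(OC)cc5)cc3c4c2C[C@H](c2ccc(OC)cc2OC)c2c(OC)cc(OC)cc2[C@H]4[C@H](c2ccc(OC)cc2)O3)c1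
F10 | step 15 | C2A epimer of 29 (furan A cis, 2S,3R) | COc1ccc([C@H]2Oc3cc4c5c(c3[C@H]2c2cc(OC)cc(OC)c2)C[C@H](c2ccc(OC)cc2OC)c2c(OC)cc(OC)cc2[C@H]5[C@H](c2ccc(OC)cc2)O4)cc1
F11 | step 16 | octaacetate of 30 | CC(=O)Oc1ccc([C@@H]2Oc3cc4c5c(c3[C@H]2c2cc(OC(C)=O)cc(OC(C)=O)c2)C[C@H](c2ccc(OC(C)=O)cc2OC(C)=O)c2c(OC(C)=O)cc(OC(C)=O)cc2[C@H]5[C@H](c2ccc(OC(C)=O)cc2)O4)cc1
A1 | alternative 1 | ring C bis-coumarin with a pivaloyloxymethyl group between the two pyranone rings | O=C1C=Cc2c(COC(=O)C(C)(C)C)c3C=CC(=O)Oc3cc2O1
A2 | alternative 1 | 3,5-dimethoxyphenylboronic acid | COc1cc(OC)cc(B(O)O)c1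
A3 | alternative 1 | twofold-symmetric bis(4-aryl-dihydrocoumarin) | O=C1C[C@H](c4cc(OC)cc(OC)c4)c2c(COC(=O)C(C)(C)C)c3[C@@H](c4cc(OC)cc(OC)c4)CC(=O)Oc3cc2O1
A4 | alternative 2 | ring C bis(aryldiazoacetate) with two 4-methoxybenzyl ethers and a pivaloyloxymethyl group | COc1ccc(COc2cc(OCc3ccc(OC)cc3)c(C(=[N+]=[N-])C(=O)OC)c(COC(=O)C(C)(C)C)c2C(=[N+]=[N-])C(=O)OC)cc1
A5 | alternative 2 | twofold-symmetric bis(cis-2-aryl-3-methoxycarbonyl-dihydrofuran) on ring C | COc1ccc([C@@H]2Oc3cc4c(c(COC(=O)C(C)(C)C)c3[C@@H]2C(=O)OC)[C@H](C(=O)OC)[C@H](c2ccc(OC)cc2)O4)cc1
A6 | alternative 3 | ring C bis(trans-3-aryl-dihydrofuran-2-carboxylic acid) with a silyloxymethyl side chain | O=C(O)[C@@H]1Oc2cc3c(c(CO[Si](C(C)C)(C(C)C)C(C)C)c2[C@H]1c1cc(OC)cc(OC)c1)[C@@H](c1cc(OC)cc(OC)c1)[C@H](C(=O)O)O3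
A7 | alternative 3 | bis(N-acyloxyphthalimide) of A6 | O=C(ON1C(=O)c2ccccc2C1=O)[C@@H]1Oc2cc3c(c(CO[Si](C(C)C)(C(C)C)C(C)C)c2[C@H]1c1cc(OC)cc(OC)c1)[C@@H](c1cc(OC)cc(OC)c1)[C@H](C(=O)ON1C(=O)c2ccccc2C1=O)O3
A8 | alternative 3 | 4-iodoanisole | COc1ccc(I)cc1
A9 | alternative 3 | twofold-symmetric bis(trans-2,3-diaryl-dihydrofuran) on ring C with a silyloxymethyl side chain | COc1ccc([C@@H]2Oc3cc4c(c(CO[Si](C(C)C)(C(C)C)C(C)C)c3[C@H]2c2cc(OC)cc(OC)c2)[C@@H](c2cc(OC)cc(OC)c2)[C@H](c2ccc(OC)cc2)O4)cc1
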